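**Retrosynthetic overview**
1. The lactone carbonyl C12 is disconnected as CO. The (E)-arylidene lactone (ring D, formed last) comes from a syn-selective Pd cyclocarbonylation of a cis 8-hydroxy-10-alkynyl cage, with no aldol or HWE on a preformed lactone.
2. The C8–OH and the C6=C7 alkene come from a Schenck ene (¹O2) transposition of a C7=C8 alkene, on the convex face of the cage.
3. The C1–O–C10 bridge (ring C, THF) and the C10–C11 bond are made in one cascade. The C10 aldehyde captures the C1 oxocarbenium ion, then an alkynylsilane attacks the caged allyl-oxocarbenium ion.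
4. Rings A and B (cyclopentene, dihydropyran) and C5/C9 come from (+)-genipin. The aryl alkyne comes from 4-iodophenyl acetate and TMS-acetylene.
5. Ring order: A/B (genipin), then C (step 4), then D (step 6).

Assumption: (+)-genipin, sold in bulk as a single enantiomer, is an acceptable chiral-pool starting material; its C5/C9 configuration matches the target SMILES.

Convention: iridoid numbering is used. C1 = acetal CH, O2, C3, C4 (CO2Me), C5, C6, C7, C8, C9, C10 = OCH, C11 = lactone α-C, C12 = lactone C=O, C13 = =CHAr. "Convex/exo" means the face carrying H5 and H9.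

**Route**

Step 1
Reactants: 1, (+)-genipin (1R,5S,9S)
Product: 2, 1-O-methylgenipin (C1 methyl acetal, major 1R anomer drawn; C10 CH2OH free)
Conditions: MeOH, BF3·OEt2 (cat.), rt
Reagents that add atoms: methanol, CO
Why: Acid-catalysed lactol-to-acetal exchange (Fischer-type) through the C1 oxocarbenium ion masks the ring-opening-prone lactol and installs the leaving group for step 4; C5/C9 are untouched, and the anomer ratio is irrelevant because C1 is re-ionised later.

Step 2
Reactants: 2, 1-O-methylgenipin
Product: 3, 1-O-methyl-10-oxogenipin (enal C7=C8–C10H=O; 1R,5S,9S)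
Conditions: MnO2 (15 equiv), CH2Cl2, rt
Reagents that add atoms: none
Why: Neutral, chemoselective MnO2 oxidation of the only allylic alcohol leaves the acetal, the push–pull enol ether and the non-acidic C9–H alone, so no stereocentre is at risk.

Step 3
Reactants: 4, 4-iodophenyl acetate; 5, trimethylsilylacetylene
Product: 6, 4-[(trimethylsilyl)ethynyl]phenyl acetate
Conditions: PdCl2(PPh3)2 (2 mol %), CuI (4 mol %), Et3N, THF, rt
Reagents that add atoms: none beyond 4 and 5
Why: Sonogashira coupling of an aryl iodide at rt with a tertiary amine base does not cleave the phenyl acetate; no stereochemistry is involved.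

Step 4
Reactants: 3, 1-O-methyl-10-oxogenipin; 6, silyl alkyne (1.5 equiv)
Product: 7, 10-exo-[(4-acetoxyphenyl)ethynyl]-1,10-anhydrogenipin. This is a tricyclic cage in which O bridges C1 and C10 (THF = C1–O–C10–C8–C9), C7=C8 is retained, and the alkynyl group sits on the convex face (1R,5S,9S,10R).
Conditions: TMSOTf (0.3 equiv), 4 Å MS, CH2Cl2, −40 → 0 °C
Reagents that add atoms: none beyond 6 (OMe and SiMe3 leave as MeOSiMe3)
Why: Proposed new method: TMSOTf ionises the acetal in preference to the aldehyde; the s-trans formyl oxygen, held 1,4 to C1, captures the C1 oxocarbenium ion on the only face it can reach (forced cis fusion, setting C1) to give a caged allyl-conjugated oxocarbenium ion (O⁺=C10–C8=C7); the aryl(silyl)alkyne then attacks C10 ipso to silicon (β-silyl, α-aryl vinyl cation, then loss of TMS⁺, which regenerates TMSOTf) from the convex face, away from the endo C1–O2 bond, setting C10; the closest known reaction types are Isobe/Ferrier C-alkynylation of glycal-derived allyl oxocarbenium ions with silylacetylenes and alkylative cyclisation of 1,4-keto-acetals to 2,5-disubstituted tetrahydrofurans.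

Step 5
Reactants: 7, caged enyne
Product: 9, 8-exo-hydroxy-Δ6,7 caged alkynol (1R,5S,8S,9S,10S), formed via the tertiary allylic hydroperoxide 8, which is reduced in the same pot
Conditions: O2, TPP (1 mol %), white LED, CH2Cl2, −10 °C; then PPh3 (1.2 equiv), −10 °C → rt
Reagents that add atoms: dioxygen, O=O (one O is retained)
Why: In this Schenck ene reaction ¹O2 selects the only electron-rich trisubstituted alkene; it must bond to C8 from the convex face, because the other face would give a trans-fused oxabicyclo[3.3.0] cage; it abstracts the exo C6–H suprafacially, because the exo site on C10 is occupied by the alkyne and C9–H abstraction would give a strongly pyramidalised C8=C9 alkene; this moves the alkene to C6=C7 and sets C8 (S), and PPh3 then cleaves only the O–O bond.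

Step 6
Reactants: 9, caged alkynol
Product: 10, 3-O-acetylprismatomerin (target)
Conditions: Pd(OAc)2 (5 mol %), 2-PyPPh2 (30 mol %), MsOH (10 mol %), CO (20 bar), toluene, 50 °C
Reagents that add atoms: carbon monoxide, [C-]#[O+]
Why: This is a Pd-catalysed cyclocarbonylation of a homopropargylic alcohol (Norton/Drent-type hydroalkoxycarbonylation) in which syn addition places the acyl carbon on C11 and H on C13 on the same side; only the C11-acyl species can be trapped by the cis C8–OH (five-membered ring), so the lactone closes with the aryl group cis to C10, which is the (E)-benzylidene; no stereocentre is touched, and the excess pyridylphosphine buffers the acid so the acetal, the tertiary allylic C–O bond and the aryl acetate survive.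

Stereocentre audit: C5 and C9 come from genipin. C1 and C10 are set in step 4, C8 in step 5, and the C11=C13 (E) geometry in step 6. None is re-ionised afterwards, because C10 is no longer allylic after step 5.

**Compound list**

| No. | Name | SMILES | Role |
|---|---|---|---|
| 1 | (+)-genipin | COC(=O)C1=CO[C@H]([C@H]2[C@@H]1CC=C2CO)O | starting material |
| 2 | 1-O-methylgenipin | COC(=O)C1=CO[C@H]([C@H]2[C@@H]1CC=C2CO)OC | intermediate |
| 3 | 1-O-methyl-10-oxogenipin | COC(=O)C1=CO[C@H]([C@H]2[C@@H]1CC=C2C=O)OC | intermediate |
| 4 | 4-iodophenyl acetate | CC(=O)Oc1ccc(I)cc1 | starting material |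
| 5 | trimethylsilylacetylene | C#C[Si](C)(C)C | starting material |
| 6 | 4-[(trimethylsilyl)ethynyl]phenyl acetate | CC(=O)Oc1ccc(C#C[Si](C)(C)C)cc1 | intermediate |
| 7 | 10-exo-[(4-acetoxyphenyl)ethynyl]-1,10-anhydrogenipin | COC(=O)C1=CO[C@@H]2O[C@@H](C#Cc3ccc(OC(C)=O)cc3)C4=CC[C@H]1[C@H]24 | intermediate |
| 8 | 8-exo-hydroperoxy-Δ6,7 cage (not isolated) | COC(=O)C1=CO[C@@H]2O[C@@H](C#Cc3ccc(OC(C)=O)cc3)[C@]4(OO)C=C[C@H]1[C@H]24 | intermediate |
| 9 | 8-exo-hydroxy-Δ6,7 caged alkynol | COC(=O)C1=CO[C@@H]2O[C@@H](C#Cc3ccc(OC(C)=O)cc3)[C@]4(O)C=C[C@H]1[C@H]24 | intermediate |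
| 10 | 3-O-acetylprismatomerin | COC(=O)C1=CO[C@@H]2O[C@H]3/C(=C\c4ccc(OC(C)=O)cc4)C(=O)O[C@]34C=C[C@H]1[C@H]24 | target |

**Totals**
- Total steps: 6.
- Longest linear sequence: 5 (1 → 2 → 3 → 7 → 9 → 10).
- No protecting-group-only steps are used.

**Three steps most likely to fail**
1. **Step 4.**
   - Risks: the alkyne may attack the open C1 oxocarbenium ion instead of C10, or loss of H9 may lead to cyclopenta[c]pyran pigments.
   - Fallback: make C10–C11 before the cage. Carry out a catalyst-controlled ProPhenol/Me2Zn 1,2-alkynylation of enal 3 with 4-ethynylphenyl acetate, then close the THF ring by mild CSA transacetalisation of C10–OH onto C1.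
2. **Step 5.**
   - Risks: the ene reaction may be slow, or O may be delivered to C7 through C9–H abstraction.
   - Fallback: use an ionic sequence instead of the pericyclic one. Epoxidise 7 on the convex face with mCPBA, open at C7 with PhSe⁻, then oxidise and eliminate the selenoxide syn toward C6 to reach the same 9.
3. **Step 6.**
   - Risks: acyl capture by the tertiary alcohol may be sluggish, 5-endo-dig cycloisomerisation may compete, or acid may ionise the allylic alcohol.
   - Fallback: separate C–H and C–C(O) bond formation. Carry out a proximal-selective syn-hydrostannation of 9 (Mo or Pd catalysis), convert the stannane to the C11 vinyl iodide, then close the lactone by base-mediated, acid-free Pd(0)/CO carbonylative lactonisation. This retains the alkene geometry and gives the same (E)-alkene.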